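**Retrosynthetic overview**
1. The target should come from flavanone 21 by Markovnikov hydration of a C6 prenyl group and then neutral hydrogenolysis of four benzyl ethers.
2. 21 is assembled in one flask from ring A ortho-silylaryl triflate 10 and (S)-β-silyloxy N-methoxy-N-methylamide 17: fluoride liberates an aryne and an alkoxide, O1–C8a forms first, then C4–C4a. The SiMe3/OTf pair, the O–SiMe3 group and the N(OMe)Me group are activating groups that leave in this step.
3. Enabling feature: in ring A, C8a (bearing O1) and C4a (bearing the C4 acyl carbon) are adjacent, and the C5 oxygen sits next to C4a. A C4a≡C8a aryne is therefore polarised for O-attack at C8a with the carbanion at C4a. The O1–C2–C3–C4 chain of ring C is a β-oxy acyl unit, so C2 can be set earlier by asymmetric ketone reduction.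
4. 10 derives from 3,5-bis(benzyloxy)phenol (silylation, lithiation/prenylation between the two benzyloxy groups, desilylation, ortho-bromination, retro-Brook/triflation). 17 derives from 3,4-bis(benzyloxy)benzoic acid (Claisen acylation, asymmetric transfer hydrogenation, silylation).
5. Ring order: rings A and B are bought as arenes; ring C is the only ring formed, in step 9.

Key step: step 9

Remark: C2 of the chromanone is the only stereocentre and is (S). 3,5-Bis(benzyloxy)phenol and 3,4-bis(benzyloxy)benzoic acid are taken as catalogue compounds.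

**Route**

Step 1
Reactants: 1 3,5-bis(benzyloxy)phenol
Product: 2 [3,5-bis(benzyloxy)phenoxy]tri(propan-2-yl)silane
Conditions: TIPSCl, imidazole, DMF, rt
Reagents that add atoms: chlorotri(propan-2-yl)silane, CC(C)[Si](Cl)(C(C)C)C(C)C
Why: O-silylation of a phenol should give a bulky silyl ether that neither directs ortho-lithiation nor migrates in the next step.

Step 2
Reactants: 2 [3,5-bis(benzyloxy)phenoxy]tri(propan-2-yl)silane; 3 1-bromo-3-methylbut-2-ene (prenyl bromide)
Product: 5 [3,5-bis(benzyloxy)-4-(3-methylbut-2-en-1-yl)phenoxy]tri(propan-2-yl)silane, via aryllithium 4 (not isolated)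
Conditions: n-BuLi, TMEDA, THF, 0 °C; then CuBr·SMe2 (10 mol%), 3, −78 °C to rt
Reagents that add atoms: none
Why: Directed ortho-metalation should occur at the one C–H flanked by two benzyloxy groups (the hindered silyloxy group does not direct), and copper-catalysed SN2 allylation of the aryllithium should install the prenyl group.

Step 3
Reactants: 5 [3,5-bis(benzyloxy)-4-(3-methylbut-2-en-1-yl)phenoxy]tri(propan-2-yl)silane
Product: 6 3,5-bis(benzyloxy)-4-(3-methylbut-2-en-1-yl)phenol
Conditions: TBAF, AcOH (1 equiv), THF, 0 °C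
Reagents that add atoms: none
Why: Buffered fluoride desilylation of an aryl silyl ether should free the phenol without touching the benzyl ethers or the alkene.

Step 4
Reactants: 6 3,5-bis(benzyloxy)-4-(3-methylbut-2-en-1-yl)phenol
Product: 7 3,5-bis(benzyloxy)-2-bromo-4-(3-methylbut-2-en-1-yl)phenol
Conditions: NBS (1.0 equiv), CH2Cl2, −78 °C
Reagents that add atoms: N-bromosuccinimide, O=C1CCC(=O)N1Br
Why: Electrophilic aromatic bromination should take place at one of the two symmetry-equivalent free positions ortho to the hydroxyl, since the trioxygenated ring is far more nucleophilic than the prenyl alkene at low temperature.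

Step 5
Reactants: 7 3,5-bis(benzyloxy)-2-bromo-4-(3-methylbut-2-en-1-yl)phenol
Product: 10 3,5-bis(benzyloxy)-4-(3-methylbut-2-en-1-yl)-2-(trimethylsilyl)phenyl trifluoromethanesulfonate, via aryl silyl ether 8 (not isolated), via lithium silylphenoxide 9 (not isolated)
Conditions: HMDS, THF, 65 °C, then evaporation; n-BuLi, THF, −78 °C; Tf2O, −78 °C to 0 °C
Reagents that add atoms: hexamethyldisilazane, C[Si](C)(C)N[Si](C)(C)C; trifluoromethanesulfonic anhydride, O=S(=O)(OS(=O)(=O)C(F)(F)F)C(F)(F)F
Why: O-silylation, bromine–lithium exchange, [1,3] O-to-C silyl shift (retro-Brook rearrangement) and O-triflation form the standard one-flask entry to ortho-silylaryl triflates, and exchange at −78 °C is much faster than benzylic deprotonation.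

Step 6
Reactants: 11 3,4-bis(benzyloxy)benzoic acid; 12 N-methoxy-N-methylacetamide
Product: 15 3-[3,4-bis(benzyloxy)phenyl]-N-methoxy-N-methyl-3-oxopropanamide, via acylimidazole 13 (not isolated), via lithium amide enolate 14 (not isolated)
Conditions: 11, CDI, THF, rt; added to 12 and LDA (2.2 equiv each), THF, −78 °C; then AcOH
Reagents that add atoms: none
Why: A crossed Claisen condensation of an amide enolate with an acyl imidazolide should give the β-keto amide, the second equivalent of enolate absorbing the acidic product proton.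

Step 7
Reactants: 15 3-[3,4-bis(benzyloxy)phenyl]-N-methoxy-N-methyl-3-oxopropanamide
Product: 16 (3S)-3-[3,4-bis(benzyloxy)phenyl]-3-hydroxy-N-methoxy-N-methylpropanamide
Conditions: RuCl[(S,S)-TsDPEN](p-cymene) (1 mol%), HCO2H/Et3N (5:2), EtOAc, 40 °C
Reagents that add atoms: none
Why: Asymmetric transfer hydrogenation (Noyori–Ikariya type) of an aryl ketone should set C3 as (S) under control of the (S,S)-diamine ligand, the aryl group being recognised by the arene ligand as in acetophenone reduction.

Step 8
Reactants: 16 (3S)-3-[3,4-bis(benzyloxy)phenyl]-3-hydroxy-N-methoxy-N-methylpropanamide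
Product: 17 (3S)-3-[3,4-bis(benzyloxy)phenyl]-N-methoxy-N-methyl-3-[(trimethylsilyl)oxy]propanamide
Conditions: TMSCl, imidazole, CH2Cl2, 0 °C
Reagents that add atoms: chlorotrimethylsilane, C[Si](C)(C)Cl
Why: O-silylation of a secondary alcohol should give a fluoride-labile ether that masks the O–H proton and does not touch the stereocentre.

Step 9
Reactants: 10 3,5-bis(benzyloxy)-4-(3-methylbut-2-en-1-yl)-2-(trimethylsilyl)phenyl trifluoromethanesulfonate; 17 (3S)-3-[3,4-bis(benzyloxy)phenyl]-N-methoxy-N-methyl-3-[(trimethylsilyl)oxy]propanamide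
Product: 21 (2S)-5,7-bis(benzyloxy)-2-[3,4-bis(benzyloxy)phenyl]-6-(3-methylbut-2-en-1-yl)-2,3-dihydro-4H-chromen-4-one, via aryne 18 (not isolated), via potassium alkoxide 19 (not isolated), via hemiaminal alkoxide 20 (not isolated)
Conditions: KF (4 equiv), 18-crown-6 (4 equiv), THF, 0 °C to rt, 10 (1.3 equiv) added slowly; then AcOH, 0 °C
Reagents that add atoms: none
Why: Proposed new method: fluoride cleaves the O–SiMe3 bond of 17 to the alkoxide 19 and, by attack at the C–SiMe3 group of 10 with loss of triflate, releases aryne 18; 19 adds through oxygen to the aryne carbon that becomes C8a, and the aryl carbanion formed at C4a attacks the amide carbonyl to give the tetrahedral hemiaminal alkoxide 20, which should collapse to the ketone only on the acidic quench. The closest known reaction type is the fluoride-induced annulation of arynes with methyl salicylates to xanthones (nucleophilic addition, then intramolecular acyl capture of the aryl anion), extended here from a phenoxide to a secondary benzylic alkoxide and from an ester to an N-methoxy-N-methylamide. Ring C is closed by 6-exo-trig attack of the aryl anion on the amide C=O. No stereocentre is created: C2 comes from 17 and its C–O bond is never broken, so (S) is retained, and because C4 stays sp3 in 20 until the quench, the base-promoted retro-oxa-Michael opening that racemises flavanones should not operate in the flask. The step needs O-attack at C8a and not at C4a, which the benzyloxy group on C5 should secure (inductive stabilisation of the C4a carbanion, aryne distortion and steric shielding of C4a, as in 3-alkoxybenzynes). It also needs acyl capture to outrun protonation of the aryl anion, which the aprotic medium, the absence of any O–H and the six-membered transition state should secure, while the weakly acidic amide α-CH2 disfavours retro-aldol and E1cB loss of the alkoxide.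

Step 10
Reactants: 21 (2S)-5,7-bis(benzyloxy)-2-[3,4-bis(benzyloxy)phenyl]-6-(3-methylbut-2-en-1-yl)-2,3-dihydro-4H-chromen-4-one
Product: 22 (2S)-5,7-bis(benzyloxy)-2-[3,4-bis(benzyloxy)phenyl]-6-(3-hydroxy-3-methylbutyl)-2,3-dihydro-4H-chromen-4-one
Conditions: Co(acac)2 (20 mol%), PhSiH3, O2 (1 atm), THF, rt
Reagents that add atoms: dioxygen, O=O
Why: Mukaiyama hydration (hydrogen-atom transfer to the trisubstituted alkene, capture of the tertiary radical by O2, reduction of the peroxide) should give the Markovnikov tertiary alcohol under neutral conditions that leave the ketone and C2 untouched.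

Step 11
Reactants: 22 (2S)-5,7-bis(benzyloxy)-2-[3,4-bis(benzyloxy)phenyl]-6-(3-hydroxy-3-methylbutyl)-2,3-dihydro-4H-chromen-4-one
Product: 23 (2S)-2-(3,4-dihydroxyphenyl)-5,7-dihydroxy-6-(3-hydroxy-3-methylbutyl)-2,3-dihydro-4H-chromen-4-one (target)
Conditions: H2 (1 atm), Pd/C (10%), EtOAc/MeOH, rt
Reagents that add atoms: none
Why: Catalytic hydrogenolysis of the four benzyl aryl ethers is neutral, so it should avoid both acid-induced cyclisation of the tertiary alcohol onto the neighbouring phenols and base-induced opening of the flavanone, leaving C2 as (S).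

**Compound list**
1 | 3,5-bis(benzyloxy)phenol | Oc1cc(OCc2ccccc2)cc(OCc2ccccc2)c1 | starting material
2 | [3,5-bis(benzyloxy)phenoxy]tri(propan-2-yl)silane | CC(C)[Si](Oc1cc(OCc2ccccc2)cc(OCc2ccccc2)c1)(C(C)C)C(C)C | intermediate
3 | 1-bromo-3-methylbut-2-ene | CC(C)=CCBr | starting material
4 | [2,6-bis(benzyloxy)-4-{[tri(propan-2-yl)silyl]oxy}phenyl]lithium | [Li]c1c(OCc2ccccc2)cc(O[Si](C(C)C)(C(C)C)C(C)C)cc1OCc1ccccc1 | intermediate
5 | [3,5-bis(benzyloxy)-4-(3-methylbut-2-en-1-yl)phenoxy]tri(propan-2-yl)silane | CC(C)=CCc1c(OCc2ccccc2)cc(O[Si](C(C)C)(C(C)C)C(C)C)cc1OCc1ccccc1 | intermediate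
6 | 3,5-bis(benzyloxy)-4-(3-methylbut-2-en-1-yl)phenol | CC(C)=CCc1c(OCc2ccccc2)cc(O)cc1OCc1ccccc1 | intermediate
7 | 3,5-bis(benzyloxy)-2-bromo-4-(3-methylbut-2-en-1-yl)phenol | CC(C)=CCc1c(OCc2ccccc2)cc(O)c(Br)c1OCc1ccccc1 | intermediate
8 | [3,5-bis(benzyloxy)-2-bromo-4-(3-methylbut-2-en-1-yl)phenoxy]trimethylsilane | CC(C)=CCc1c(OCc2ccccc2)cc(O[Si](C)(C)C)c(Br)c1OCc1ccccc1 | intermediate
9 | lithium 3,5-bis(benzyloxy)-4-(3-methylbut-2-en-1-yl)-2-(trimethylsilyl)phenolate | [Li+].CC(C)=CCc1c(OCc2ccccc2)cc([O-])c([Si](C)(C)C)c1OCc1ccccc1 | intermediate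
10 | 3,5-bis(benzyloxy)-4-(3-methylbut-2-en-1-yl)-2-(trimethylsilyl)phenyl trifluoromethanesulfonate | CC(C)=CCc1c(OCc2ccccc2)cc(OS(=O)(=O)C(F)(F)F)c([Si](C)(C)C)c1OCc1ccccc1 | intermediate
11 | 3,4-bis(benzyloxy)benzoic acid | OC(=O)c1ccc(OCc2ccccc2)c(OCc2ccccc2)c1 | starting material
12 | N-methoxy-N-methylacetamide | CC(=O)N(C)OC | starting material
13 | [3,4-bis(benzyloxy)phenyl](1H-imidazol-1-yl)methanone | O=C(c1ccc(OCc2ccccc2)c(OCc2ccccc2)c1)n1ccnc1 | intermediate
14 | lithium 1-[methoxy(methyl)amino]ethen-1-olate | [Li+].C=C([O-])N(C)OC | intermediate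
15 | 3-[3,4-bis(benzyloxy)phenyl]-N-methoxy-N-methyl-3-oxopropanamide | CON(C)C(=O)CC(=O)c1ccc(OCc2ccccc2)c(OCc2ccccc2)c1 | intermediate
16 | (3S)-3-[3,4-bis(benzyloxy)phenyl]-3-hydroxy-N-methoxy-N-methylpropanamide | CON(C)C(=O)C[C@@H](c1ccc(OCc2ccccc2)c(OCc2ccccc2)c1)O | intermediate
17 | (3S)-3-[3,4-bis(benzyloxy)phenyl]-N-methoxy-N-methyl-3-[(trimethylsilyl)oxy]propanamide | CON(C)C(=O)C[C@@H](c1ccc(OCc2ccccc2)c(OCc2ccccc2)c1)O[Si](C)(C)C | intermediate
18 | 3,5-bis(benzyloxy)-4-(3-methylbut-2-en-1-yl)benzyne (1,2-didehydrobenzene) | C1#CC(OCc2ccccc2)=C(CC=C(C)C)C(OCc2ccccc2)=C1 | intermediate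
19 | potassium (1S)-1-[3,4-bis(benzyloxy)phenyl]-3-[methoxy(methyl)amino]-3-oxopropan-1-olate | [K+].CON(C)C(=O)C[C@@H](c1ccc(OCc2ccccc2)c(OCc2ccccc2)c1)[O-] | intermediate
20 | potassium (2S)-5,7-bis(benzyloxy)-2-[3,4-bis(benzyloxy)phenyl]-4-[methoxy(methyl)amino]-6-(3-methylbut-2-en-1-yl)-3,4-dihydro-2H-chromen-4-olate (both C4 epimers) | [K+].CON(C)C1([O-])C[C@@H](c2ccc(OCc3ccccc3)c(OCc3ccccc3)c2)Oc2cc(OCc3ccccc3)c(CC=C(C)C)c(OCc3ccccc3)c21 | intermediate
21 | (2S)-5,7-bis(benzyloxy)-2-[3,4-bis(benzyloxy)phenyl]-6-(3-methylbut-2-en-1-yl)-2,3-dihydro-4H-chromen-4-one | CC(C)=CCc1c(OCc2ccccc2)cc2c(c1OCc1ccccc1)C(=O)C[C@@H](c1ccc(OCc3ccccc3)c(OCc3ccccc3)c1)O2 | intermediate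
22 | (2S)-5,7-bis(benzyloxy)-2-[3,4-bis(benzyloxy)phenyl]-6-(3-hydroxy-3-methylbutyl)-2,3-dihydro-4H-chromen-4-one | CC(C)(O)CCc1c(OCc2ccccc2)cc2c(c1OCc1ccccc1)C(=O)C[C@@H](c1ccc(OCc3ccccc3)c(OCc3ccccc3)c1)O2 | intermediate
23 | (2S)-2-(3,4-dihydroxyphenyl)-5,7-dihydroxy-6-(3-hydroxy-3-methylbutyl)-2,3-dihydro-4H-chromen-4-one | CC(C)(O)CCc1c(O)cc2c(c1O)C(=O)C[C@@H](c1ccc(O)c(O)c1)O2 | target

**Step count:** 11 steps in total. The longest linear sequence is 8 steps (steps 1–5, then 9–11); the side branch is 3 steps (6–8).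

**Steps most likely to fail**

Step 9 (proposed new method). The aryl anion may be protonated or diverted before acyl capture, leaving an uncyclised aryl ether. Fluoride or the hemiaminal alkoxide may add to the aryne in competition. Enantiopurity may erode if the hemiaminal collapses early and the flavanone opens by retro-oxa-Michael reaction. The fallback sets out from 7 and comes back at 21, using known chemistry only. Bromophenol 7 should be converted with n-BuLi (2.2 equiv, THF, −78 °C) into the O,C-dilithio species and acylated with 12 to give hydroxyacetophenone F1. Condensation with N,N-dimethylformamide dimethyl acetal should give enaminone F2, which should cyclise on mild acid (AcOH) to chromone F3. Asymmetric conjugate addition of [3,4-bis(benzyloxy)phenyl]boronic acid to F3, catalysed by Pd(OCOCF3)2 and the t-BuPyOx antipode that gives the (2S) adduct ((R)-t-BuPyOx is expected, by analogy with cyclic enones), should then return to 21.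

Step 4. The prenyl double bond may be brominated, or the ring brominated twice, in competition with the single ring bromination. The fallback sets out from 6 and comes back at 10, replacing halogenation by directed ortho-metalation. Phenol 6 should react with isopropyl isocyanate (Et3N, CH2Cl2) to give aryl carbamate F4. In-situ N-silylation (TBSOTf, TMEDA), carbamate-directed ortho-lithiation (n-BuLi, TMEDA, Et2O, −78 °C) and a TMSCl quench should give silyl carbamate F5. Cleavage with Et2NH/DBU (MeCN, 40 °C) should free silylphenol F6, which is triflated with PhNTf2 in the same flask to give 10.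

Step 10. Hydrogen-atom transfer may lead to reduction of the alkene or of the aryl ketone and not to hydration, radicals may abstract benzylic ether hydrogens, and conversion may stall. The fallback sets out from 21 and comes back at 22 by a polar sequence. Epoxidation of the prenyl alkene (mCPBA, NaHCO3, CH2Cl2, 0 °C) should give epoxide F7. LiEt3BH (THF, 0 °C) should open the epoxide at the less substituted carbon and also reduce the C4 ketone, giving diol F8. Selective oxidation of the secondary benzylic alcohol with Dess–Martin periodinane (NaHCO3, CH2Cl2) should give 22.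

**Further compounds**
F1 | step 9 | 1-[2,4-bis(benzyloxy)-6-hydroxy-3-(3-methylbut-2-en-1-yl)phenyl]ethan-1-one | CC(=O)c1c(O)cc(OCc2ccccc2)c(CC=C(C)C)c1OCc1ccccc1
F2 | step 9 | (2E)-1-[2,4-bis(benzyloxy)-6-hydroxy-3-(3-methylbut-2-en-1-yl)phenyl]-3-(dimethylamino)prop-2-en-1-one | CN(C)/C=C/C(=O)c1c(O)cc(OCc2ccccc2)c(CC=C(C)C)c1OCc1ccccc1
F3 | step 9 | 5,7-bis(benzyloxy)-6-(3-methylbut-2-en-1-yl)-4H-chromen-4-one | CC(C)=CCc1c(OCc2ccccc2)cc2occc(=O)c2c1OCc1ccccc1
F4 | step 4 | 3,5-bis(benzyloxy)-4-(3-methylbut-2-en-1-yl)phenyl propan-2-ylcarbamate | CC(C)NC(=O)Oc1cc(OCc2ccccc2)c(CC=C(C)C)c(OCc2ccccc2)c1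
F5 | step 4 | 3,5-bis(benzyloxy)-4-(3-methylbut-2-en-1-yl)-2-(trimethylsilyl)phenyl propan-2-ylcarbamate | CC(C)NC(=O)Oc1cc(OCc2ccccc2)c(CC=C(C)C)c(OCc2ccccc2)c1[Si](C)(C)C
F6 | step 4 | 3,5-bis(benzyloxy)-4-(3-methylbut-2-en-1-yl)-2-(trimethylsilyl)phenol | CC(C)=CCc1c(OCc2ccccc2)cc(O)c([Si](C)(C)C)c1OCc1ccccc1
F7 | step 10 | (2S)-5,7-bis(benzyloxy)-2-[3,4-bis(benzyloxy)phenyl]-6-[(3,3-dimethyloxiran-2-yl)methyl]-2,3-dihydro-4H-chromen-4-one | CC1(C)OC1Cc1c(OCc2ccccc2)cc2c(c1OCc1ccccc1)C(=O)C[C@@H](c1ccc(OCc3ccccc3)c(OCc3ccccc3)c1)O2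
F8 | step 10 | (2S)-5,7-bis(benzyloxy)-2-[3,4-bis(benzyloxy)phenyl]-6-(3-hydroxy-3-methylbutyl)-3,4-dihydro-2H-chromen-4-ol | CC(C)(O)CCc1c(OCc2ccccc2)cc2c(c1OCc1ccccc1)C(O)C[C@@H](c1ccc(OCc3ccccc3)c(OCc3ccccc3)c1)O2
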